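(Readings and results were computed with made-up constants; scatter was added.)

I began from a one-step world, in which free monomer fell by a single pseudo-first-order decay with rate k[free monomer]. Integrated, that rate meant the share of [free monomer] left was one half raised to the number of half-lives elapsed. The flasks and the question stood so:

| flask | free monomer | initiator | remark | time |
|---|---|---|---|---|
| red | 2 M | 5.7 mol% | run made earlier |  |
| teal | 2 M | 11 mol% | run made earlier |  |
| cedar | 2.0 M | 13 mol% |  | 6.0 h |
| ash | 2.0 M | 10 mol% |  | 6.0 h |
| larch | 2.0 M | 17 mol% |  | 6.0 h |

| run | time / h | monomer in chains / % | free monomer / % |
|---|---|---|---|
| red | 0.500 | 22 | 57 |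
| red | 1.50 | 55 | 15 |
| red | 3.00 | 71 | 2 |
| red | 4.00 | 73 | 1 |
| red | 6.00 | 73 | 0 |
| teal | 1.33 | 70 | 6 |
| teal | 2.50 | 78 | 0 |
| teal | 4.00 | 79 | 0 |
| teal | 5.00 | 78 | 0 |
| teal | 6.00 | 78 | 2 |

(readings scatter by 1.5 percentage points)

- which of these there is most of at the end, counted by the free monomer in it, cedar (free monomer / monomer in chains)
- which of these there is most of at the end, counted by the free monomer in it, ash (free monomer / monomer in chains)
- which of these there is most of at the end, counted by the free monomer in it, larch (free monomer / monomer in chains)
- the largest of these amounts at the end, in percent of the free monomer charged, cedar
- the largest of these amounts at the end, in percent of the free monomer charged, ash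
- the largest of these amounts at the end, in percent of the free monomer charged, larch

- a species is counted by the free monomer in it: one self-condensation product counts as two
- candidate steps: free monomer + initiator -> living end + monomer in chains; 2 free monomer -> self-condensation product; free monomer + living end -> monomer in chains + living end

I read the half-life of free monomer from the charge to one reading, in red from 15% left at 1.50 h and in teal from 6% left at 1.33 h:

half-life = ln(2) × time / ln(charged / left)
red: 0.548 h; teal: 0.328 h

Teal, with more initiator than red, had the shorter half-life, and cedar, ash and larch each carried more initiator than red, so I took the red value as my estimate of the long end for them: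

count = 6.0 h / 0.548 h = 10.9
share left = 0.0506%

This number of half-lives in the run, the half-life count, was what I carried forward.

Then I turned the question round. In red, monomer in chains had overtaken free monomer by 1.50 h, at 55% against 15%, which was a count of 2.74. On that curve stretched in time, free monomer could lead at 6.0 h only with a half-life of at least 2.19 h, and that was 4.00 times the red one. So I committed to monomer in chains for cedar, ash and larch. The count gave no percentage of my own, because it tells how much free monomer went, not how it split.

The forecast named monomer in chains for these flasks too, with 79.5% for cedar, 77.5% for ash and 81.2% for larch, reasoning “so 6 h is effectively complete in all three new runs”.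

The flask gave monomer in chains for cedar at 81.2%, monomer in chains for ash at 78.6% and monomer in chains for larch at 83.6%, so the forecast held within its margin. Ash had 0.299% free monomer at 3.00 h, where half the count gives 2.25%, so ash stood below my long end.

    free monomer + initiator → living end + monomer in chains (k = 0.0150 M⁻¹ min⁻¹)
    2 free monomer → self-condensation product (k = 0.00260 M⁻¹ min⁻¹)
    free monomer + living end → monomer in chains + living end, rate k3*[living end]*[free monomer] (k = 0.250 M⁻¹ min⁻¹)

The neighbour, ash with 17 mol% of initiator, lay above teal's loading, so teal's half-life gave it a count of 18.3 and a share left of <0.001%. Computed, that neighbour ended with 0% free monomer and 83.6% monomer in chains.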